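The target is cut at both bonds to the ester carbonyl carbon C1 of the hexacosanoyl chain: C1–C2 and C1–O of the 2-arylethyl ester. C1 is a lone carbon flanked by an unbranched C25 alkyl chain and the primary tyrosol oxygen, so carbon monoxide can supply it. One palladium-hydride-catalysed hydroalkoxycarbonylation joins pentacos-1-ene, CO and unprotected tyrosol and forms both bonds at once; the para-hydroxyphenyl ring (the only ring) and its phenolic OH are spectators. The precursor is the terminal C25 alkene, made in one copper-catalysed coupling of 1-bromodocosane with allylmagnesium bromide. The carbonylation product is the target itself.

Key step: step 2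

Remark: 1, 2, 4, 5 and the catalyst components are taken as purchased; the target has no stereocentre. The carbon count is C22 (bromide) + C3 (allyl) = C25 alkene, plus one carbon from CO = C26 acyl chain.

Step 1
Reactants: 1 1-bromodocosane; 2 allylmagnesium bromide
Product: 3 pentacos-1-ene (1-pentacosene)
Conditions: 2 (1.5 equiv, 1.0 M in Et2O), Li2CuCl4 (3 mol%), THF, 0 °C → rt; aq. NH4Cl; silica plug (hexane), crystallisation from acetone
Reagents that add atoms: none
Why: Copper-catalysed Kumada-type alkyl–allyl cross-coupling at an unhindered primary bromide should be clean, and because the allyl group is symmetric, alpha or gamma delivery gives the same terminal alkene; no stereocentre is formed.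

Step 2
Reactants: 3 pentacos-1-ene; 4 tyrosol, 2-(4-hydroxyphenyl)ethanol; 5 carbon monoxide
Product: 6 2-(4-hydroxyphenyl)ethyl hexacosanoate
Conditions: Pd(OAc)2 (1 mol%), 1,2-bis(di-tert-butylphosphinomethyl)benzene (5 mol%), MeSO3H (10 mol%), 4 (2 equiv), CO (30 bar), toluene/1,4-dioxane, 100 °C; water wash, chromatography, crystallisation
Reagents that add atoms: none
Why: Pd(OAc)2, the bulky diphosphine and MeSO3H should generate a cationic divalent palladium hydride [(P–P)PdH]+ that inserts the alkene, with reversible beta-hydride elimination and reinsertion funnelling any internal isomer to the terminal alkyl–palladium; CO insertion then gives the linear acyl–palladium (C1–C2 bond), and alcoholysis by the primary hydroxyl of tyrosol forms the C1–O bond and returns the hydride. The closest known reaction type is the linear-selective, isomerising alkoxycarbonylation of long-chain alkenes with this catalyst system, which also runs with primary alcohols in near-stoichiometric amount. No ring is closed and no stereocentre is formed. Linear over branched selectivity is required and is secured by the steric demand of the di-tert-butylphosphino groups acting on an unbranched 1-alkene. Selectivity for the aliphatic over the phenolic hydroxyl is required and should rest on the higher nucleophilicity of the primary alcohol, on the acidic medium that keeps the phenol un-ionised, and on the twofold excess of tyrosol, which suppresses diacylation and should transesterify any aryl ester back to the more stable alkyl ester. Alkylation of the phenol ring by the alkene should be negligible because the sulfonic acid is only catalytic and the solvent is non-ionising.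

Compound list
1 | 1-bromodocosane | CCCCCCCCCCCCCCCCCCCCCCBr | starting material
2 | allylmagnesium bromide | C=CC[Mg]Br | starting material
3 | pentacos-1-ene (1-pentacosene) | C=CCCCCCCCCCCCCCCCCCCCCCCC | intermediate
4 | tyrosol, 2-(4-hydroxyphenyl)ethanol | OCCc1ccc(O)cc1 | starting material
5 | carbon monoxide | [C-]#[O+] | starting material
6 | 2-(4-hydroxyphenyl)ethyl hexacosanoate | CCCCCCCCCCCCCCCCCCCCCCCCCC(=O)OCCc1ccc(O)cc1 | target

Total step count: 2
Longest linear sequence: 2 steps (1 → 3 → 6)

Steps most likely to fail (the route has only two steps, so both are ranked, the key step first)

1. Step 2. Two processes may go wrong. Acyl transfer may lose its chemoselectivity, with acylation of the phenolic oxygen or double acylation. Alternatively, alcoholysis of the acyl–palladium may stall at the low concentration of a stoichiometric, poorly soluble alcohol, so that the alkene only isomerises and palladium metal precipitates. The fallback separates the carbonylation from the union with tyrosol and sets out from 3. Carbonylation in methanol, where the nucleophile is the solvent and no second hydroxyl competes (Pd(OAc)2, the same diphosphine, MeSO3H, CO 30 bar, MeOH/toluene, 90 °C), should give methyl hexacosanoate F1. Saponification (LiOH, THF/MeOH/H2O, 60 °C, then HCl) should give hexacosanoic acid F2. Fischer esterification of F2 with an excess of tyrosol 4 (p-TsOH·H2O 5 mol%, toluene, Dean–Stark), under which a phenol is not acylated, comes back to the route at 6.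

2. Step 1. Displacement at the unactivated primary carbon–bromine bond may remain incomplete, with competing bromine–magnesium exchange and reductive homocoupling of the Grignard reagent. Residual halide and saturated hydrocarbon would be hard to remove from the waxy alkene. The saturated hydrocarbons are inert in step 2 and would leave at the final chromatography; residual bromide is the real concern. The fallback reverses the polarity of the coupling and sets out from 1. Magnesium insertion (Mg turnings, cat. 1,2-dibromoethane, THF, 50 °C) should give docosylmagnesium bromide F3, which is allylated with allyl bromide (CuBr·SMe2 5 mol%, THF, 0 °C → rt). The displacement now takes place at a reactive allylic carbon, and the sequence comes back to the route at 3.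

Further compounds
F1 | step 2 | methyl hexacosanoate | CCCCCCCCCCCCCCCCCCCCCCCCCC(=O)OC
F2 | step 2 | hexacosanoic acid | CCCCCCCCCCCCCCCCCCCCCCCCCC(=O)O
F3 | step 1 | docosylmagnesium bromide | CCCCCCCCCCCCCCCCCCCCCC[Mg]Br
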